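**Strategy.** Everything rests on closing ring C across C3–C4. Because C4 is a carbonyl carbon flanked by C3, it can be carried as a silyl enol ether whose terminal CH2 serves as an alkene. Ring-closing metathesis with a vinyl group on C2 then forms C3=C4, closes the pyranone ring and delivers C4 as a masked ketone in one neutral operation that leaves the epimerisable O1–C2 benzylic centre untouched. The precursor is an (S)-aryl 1-arylallyl ether: ring A carries the ether oxygen (O1) and, ortho to it, a 1-(silyloxy)vinyl group; ring B carries both prenyl groups. The C2 centre is set beforehand by iridium-catalysed allylic etherification.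

Key step: step 9

**Remarks and assumptions**

- Flavanone numbering is used (O1, C2, C3, C4, C4a to C8a; ring A = fused benzo ring, ring B = 2-aryl group, ring C = pyranone).
- Abbreviations: MOM = methoxymethyl; TBS = tert-butyldimethylsilyl; prenyl = 3-methylbut-2-en-1-yl; Ar = 4-(methoxymethoxy)-3,5-diprenylphenyl; H2IMes = 1,3-dimesityl-4,5-dihydroimidazol-2-ylidene; L = O,O'-(S)-1,1'-binaphthyl-2,2'-diyl N,N-bis[(S)-1-phenylethyl]phosphoramidite.
- Assumption: the (Sa,Sc,Sc) antipode of L is taken to deliver the (S)-ether in step 7; should the first run show the opposite sense, the mirror-image ligand is used with no other change.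
- Configuration check: in 13, 14, 15 and 19 the C2 centre keeps one spatial arrangement and one priority order (O1 > ring-B carbon > vinyl carbon or C3 > H), so it is S throughout.
- Design choices: both phenols are MOM ethers, inert to the tin, hydride, aryloxide and carbene chemistry and removed together with the enol ether in one acid step. The enol ether is TBS, robust enough to handle and small enough for metathesis. The key step is run dilute with benzoquinone and with removal of ethylene to protect the prenyl groups and C2.

**Route**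

Step 1
Reactants: 1 3,5-dibromo-4-hydroxybenzaldehyde
Product: 2 3,5-dibromo-4-(methoxymethoxy)benzaldehyde
Conditions: MOMCl (1.5 equiv), i-Pr2NEt (2 equiv), CH2Cl2, 0 °C → rt
Reagents that add atoms: chloromethyl methyl ether (MOMCl), COCCl
Why: Williamson-type O-alkylation of the acidic phenol by the small, highly reactive α-chloro ether, which can reach the oxygen between the two bromines, while the aldehyde is inert to amine base and alkylating agent.

Step 2
Reactants: 2 3,5-dibromo-4-(methoxymethoxy)benzaldehyde; 3 tributyl(3-methylbut-2-en-1-yl)stannane (2.5 equiv)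
Product: 5 4-(methoxymethoxy)-3,5-bis(3-methylbut-2-en-1-yl)benzaldehyde, via monoprenylated bromoaldehyde 4 (not isolated)
Conditions: Pd(PPh3)4 (8 mol%), DMF, 100 °C, degassed
Reagents that add atoms: none
Why: Twofold Stille coupling in which each aryl–bromine bond undergoes oxidative addition, the prenyl group is transferred from tin and reductive elimination occurs at the unsubstituted allyl terminus because the tertiary terminus is too hindered, so the linear prenyl arene should form under neutral conditions that spare aldehyde and MOM ether.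

Step 3
Reactants: 5 4-(methoxymethoxy)-3,5-bis(3-methylbut-2-en-1-yl)benzaldehyde
Product: 6 ethyl (E)-3-Ar-prop-2-enoate
Conditions: Ph3P=CHCO2Et (1.2 equiv), toluene, 80 °C
Reagents that add atoms: ethyl (triphenylphosphoranylidene)acetate, CCOC(=O)C=P(c1ccccc1)(c1ccccc1)c1ccccc1
Why: Wittig olefination with a stabilised ylide, which reacts reversibly through the anti oxaphosphetane and should therefore give the (E)-cinnamate without any added base.

Step 4
Reactants: 6 ethyl (E)-3-Ar-prop-2-enoate
Product: 8 (E)-3-Ar-prop-2-en-1-ol, via enal 7 (not isolated)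
Conditions: i-Bu2AlH (2.5 equiv), CH2Cl2, −78 → −20 °C; aqueous KNaC4H4O6 work-up
Reagents that add atoms: none
Why: 1,2-Reduction of the conjugated ester by the electrophilic aluminium hydride through the aldehyde to the allylic alcohol, a reagent that does not reduce the conjugated alkene and leaves prenyl and MOM groups alone.

Step 5
Reactants: 8 (E)-3-Ar-prop-2-en-1-ol
Product: 9 (E)-3-Ar-prop-2-en-1-yl methyl carbonate
Conditions: ClCO2Me (1.5 equiv), pyridine (3 equiv), CH2Cl2, 0 °C
Reagents that add atoms: methyl chloroformate, COC(=O)Cl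
Why: Acylation of the primary allylic alcohol through the acylpyridinium ion gives the linear carbonate that acts as the leaving group in the iridium step.

Step 6
Reactants: 10 2,4-dihydroxyacetophenone
Product: 11 1-[2-hydroxy-4-(methoxymethoxy)phenyl]ethan-1-one
Conditions: MOMCl (1.1 equiv), i-Pr2NEt (1.3 equiv), CH2Cl2, 0 °C
Reagents that add atoms: chloromethyl methyl ether (MOMCl), COCCl
Why: Site-selective O-alkylation, because the 2-hydroxyl is held in a hydrogen bond to the acetyl oxygen and is far less nucleophilic than the 4-hydroxyl.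

Step 7
Reactants: 9 (E)-3-Ar-prop-2-en-1-yl methyl carbonate; 11 1-[2-hydroxy-4-(methoxymethoxy)phenyl]ethan-1-one (2.0 equiv)
Product: 13 1-[4-(methoxymethoxy)-2-{[(1S)-1-Ar-prop-2-en-1-yl]oxy}phenyl]ethan-1-one, via sodium aryloxide 12 (not isolated)
Conditions: 11, NaH (2.0 equiv), THF, 0 °C → rt; then 9, [Ir(cod)Cl]2 (2 mol%), (Sa,Sc,Sc)-L (4 mol%; catalyst pre-activated with n-PrNH2), THF, 40 °C
Reagents that add atoms: none
Why: Iridium-catalysed asymmetric allylic etherification in which the linear carbonate ionises on the cyclometalated iridium–phosphoramidite catalyst to a π-allyl complex and the aryloxide attacks the aryl-substituted terminus anti to the metal on the face left open by the ligand, which gives the branched ether and sets C2 as S under catalyst control, while the two ortho prenyl groups twist the ring-B MOM ether out of conjugation and so slow re-ionisation of the product.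

Step 8
Reactants: 13 1-[4-(methoxymethoxy)-2-{[(1S)-1-Ar-prop-2-en-1-yl]oxy}phenyl]ethan-1-one
Product: 14 TBS enol ether of 13, the (S)-aryl 1-arylallyl ether bearing an ortho 1-(tert-butyldimethylsilyloxy)vinyl group
Conditions: t-BuMe2SiOTf (1.3 equiv), Et3N (2.5 equiv), CH2Cl2, −20 → 0 °C; cold aqueous NaHCO3; filtration through Et3N-deactivated silica; used promptly
Reagents that add atoms: tert-butyldimethylsilyl trifluoromethanesulfonate, CC(C)(C)[Si](C)(C)OS(=O)(=O)C(F)(F)F
Why: Soft enolisation, in which O-silylation of the carbonyl is followed by amine deprotonation of the methyl group, the only α-carbon, so the 1-aryl-1-silyloxyethene should form without strong base and the C2 ether centre, the MOM ethers and the alkenes stay untouched.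

Step 9
Reactants: 14 TBS enol ether of 13
Product: 15 (S)-4-(tert-butyldimethylsilyloxy)-7-(methoxymethoxy)-2-Ar-2H-chromene
Conditions: RuCl2(H2IMes)(=CH-C6H4-2-O-i-Pr) (second-generation Hoveyda–Grubbs catalyst, 5 mol%, a second portion if needed), 1,4-benzoquinone (10 mol%), toluene (0.005 M), 70 °C, slow argon sparge
Reagents that add atoms: none
Why: The ruthenium benzylidene exchanges onto the monosubstituted vinyl group at C2, the new alkylidene adds intramolecularly to the 1,1-disubstituted silyl enol ether in a [2+2] step and cycloreversion releases Ru=CH2, which leaves as ethylene. The closest known reaction type is ring-closing metathesis of olefinic silyl enol ethers to cyclic silyl enol ethers, together with the closure of ortho-vinyl aryl allyl ethers to 2H-chromenes. Ring C (O1, C2, C3, C4, C4a, C8a) closes as a six-membered ring with the new C3=C4 bond endocyclic, a favourable closure because ring A holds the two alkenes ortho to each other. No stereocentre is formed, and the C2 centre from step 7 is carried through because no bond to C2 is made or broken and neither acid nor base is present; benzoquinone is added to intercept ruthenium hydrides that could move C3=C4 towards C2. The step needs chemoselectivity among four alkenes, secured by the substitution pattern: only the two terminal alkenes load and close readily, whereas the trisubstituted prenyl alkenes react slowly and could reach C3 only through a four-atom bridge across meta positions of ring B, and high dilution with removal of ethylene keeps them from cross-metathesis.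

Step 10
Reactants: 15 (S)-4-(tert-butyldimethylsilyloxy)-7-(methoxymethoxy)-2-Ar-2H-chromene
Product: 19 (2S)-7-hydroxy-2-[4-hydroxy-3,5-bis(3-methylbut-2-en-1-yl)phenyl]-2,3-dihydro-4H-chromen-4-one, via bis-MOM flavanone 16 (not isolated), via 7-O-MOM flavanone 17 (not isolated), via 4'-O-MOM flavanone 18 (not isolated)
Conditions: HCl (about 1 M) in MeOH/THF (4:1), 0 °C, then 40 °C
Reagents that add atoms: none
Why: Acid-catalysed solvolysis, in which C3 of the silyl enol ether is protonated at 0 °C to unveil the C4 ketone and the two MOM acetals then undergo methanolysis in either order, while C2 carries no enolisable hydrogen and ring C opens only slowly in dilute acid, so the S configuration should be kept.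

**Compound list**

1 | 3,5-dibromo-4-hydroxybenzaldehyde | O=Cc1cc(Br)c(O)c(Br)c1 | starting material
2 | 3,5-dibromo-4-(methoxymethoxy)benzaldehyde | COCOc1c(Br)cc(C=O)cc1Br | intermediate
3 | tributyl(3-methylbut-2-en-1-yl)stannane | CCCC[Sn](CCCC)(CCCC)CC=C(C)C | starting material
4 | 3-bromo-4-(methoxymethoxy)-5-(3-methylbut-2-en-1-yl)benzaldehyde (formed in the flask, not isolated) | COCOc1c(Br)cc(C=O)cc1CC=C(C)C | intermediate
5 | 4-(methoxymethoxy)-3,5-bis(3-methylbut-2-en-1-yl)benzaldehyde | COCOc1c(CC=C(C)C)cc(C=O)cc1CC=C(C)C | intermediate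
6 | ethyl (2E)-3-[4-(methoxymethoxy)-3,5-bis(3-methylbut-2-en-1-yl)phenyl]prop-2-enoate | CCOC(=O)/C=C/c1cc(CC=C(C)C)c(OCOC)c(CC=C(C)C)c1 | intermediate
7 | (2E)-3-[4-(methoxymethoxy)-3,5-bis(3-methylbut-2-en-1-yl)phenyl]prop-2-enal (formed in the flask, not isolated) | O=C/C=C/c1cc(CC=C(C)C)c(OCOC)c(CC=C(C)C)c1 | intermediate
8 | (2E)-3-[4-(methoxymethoxy)-3,5-bis(3-methylbut-2-en-1-yl)phenyl]prop-2-en-1-ol | OC/C=C/c1cc(CC=C(C)C)c(OCOC)c(CC=C(C)C)c1 | intermediate
9 | (2E)-3-[4-(methoxymethoxy)-3,5-bis(3-methylbut-2-en-1-yl)phenyl]prop-2-en-1-yl methyl carbonate | COC(=O)OC/C=C/c1cc(CC=C(C)C)c(OCOC)c(CC=C(C)C)c1 | intermediate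
10 | 2,4-dihydroxyacetophenone | CC(=O)c1ccc(O)cc1O | starting material
11 | 1-[2-hydroxy-4-(methoxymethoxy)phenyl]ethan-1-one | CC(=O)c1ccc(OCOC)cc1O | intermediate
12 | sodium 2-acetyl-5-(methoxymethoxy)phenolate (formed in the flask, not isolated) | CC(=O)c1ccc(OCOC)cc1[O-].[Na+] | intermediate
13 | 1-[4-(methoxymethoxy)-2-({(1S)-1-[4-(methoxymethoxy)-3,5-bis(3-methylbut-2-en-1-yl)phenyl]prop-2-en-1-yl}oxy)phenyl]ethan-1-one | CC(C)=CCc1cc([C@H](C=C)Oc2cc(OCOC)ccc2C(C)=O)cc(CC=C(C)C)c1OCOC | intermediate
14 | tert-butyl({1-[4-(methoxymethoxy)-2-({(1S)-1-[4-(methoxymethoxy)-3,5-bis(3-methylbut-2-en-1-yl)phenyl]prop-2-en-1-yl}oxy)phenyl]ethenyl}oxy)dimethylsilane | CC(C)=CCc1cc([C@H](C=C)Oc2cc(OCOC)ccc2C(=C)O[Si](C)(C)C(C)(C)C)cc(CC=C(C)C)c1OCOC | intermediate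
15 | tert-butyl({(2S)-7-(methoxymethoxy)-2-[4-(methoxymethoxy)-3,5-bis(3-methylbut-2-en-1-yl)phenyl]-2H-chromen-4-yl}oxy)dimethylsilane | CC(C)=CCc1cc([C@@H]2C=C(O[Si](C)(C)C(C)(C)C)c3ccc(OCOC)cc3O2)cc(CC=C(C)C)c1OCOC | intermediate
16 | (2S)-7-(methoxymethoxy)-2-[4-(methoxymethoxy)-3,5-bis(3-methylbut-2-en-1-yl)phenyl]-2,3-dihydro-4H-chromen-4-one (formed in the flask, not isolated) | CC(C)=CCc1cc([C@@H]2CC(=O)c3ccc(OCOC)cc3O2)cc(CC=C(C)C)c1OCOC | intermediate
17 | (2S)-2-[4-hydroxy-3,5-bis(3-methylbut-2-en-1-yl)phenyl]-7-(methoxymethoxy)-2,3-dihydro-4H-chromen-4-one (formed in the flask, not isolated) | CC(C)=CCc1cc([C@@H]2CC(=O)c3ccc(OCOC)cc3O2)cc(CC=C(C)C)c1O | intermediate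
18 | (2S)-7-hydroxy-2-[4-(methoxymethoxy)-3,5-bis(3-methylbut-2-en-1-yl)phenyl]-2,3-dihydro-4H-chromen-4-one (formed in the flask, not isolated) | CC(C)=CCc1cc([C@@H]2CC(=O)c3ccc(O)cc3O2)cc(CC=C(C)C)c1OCOC | intermediate
19 | (2S)-7-hydroxy-2-[4-hydroxy-3,5-bis(3-methylbut-2-en-1-yl)phenyl]-2,3-dihydro-4H-chromen-4-one | CC(C)=CCc1cc([C@@H]2CC(=O)c3ccc(O)cc3O2)cc(CC=C(C)C)c1O | target

**Step count**

Total step count: 10.
Longest linear sequence: 9 steps (from 1 to 19 through steps 1 to 5 and 7 to 10).

**The three steps most likely to fail**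

1. Step 9 (ring-closing metathesis). What may go wrong: the carbene may load on the electron-rich enol ether and rest as an unreactive oxygen-substituted carbene, so that closure stalls. The prenyl groups may also be cut back by cross-metathesis with ethylene or join in intermolecular cross-metathesis, and ruthenium hydrides may shift double bonds. Fallback (no metathesis; ring C closed by oxa-Michael addition and C2 secured by resolution): the fallback sets out from 5 and 11. Claisen–Schmidt condensation (KOH, EtOH, rt) should give the 2'-hydroxychalcone F1. NaOAc in refluxing EtOH should cyclise it to the racemic bis-MOM flavanone F2. Kinetic resolution by asymmetric transfer hydrogenation (RhCl(C5Me5)[(R,R)-TsDPEN], HCO2H/Et3N, EtOAc, rt, stopped near half conversion) should reduce the (2R)-ketone to the cis-(2R,4R)-flavan-4-ol F3, which is separated, and leave the (2S)-ketone, which is compound 16. The route is rejoined at 16, which the methanolic HCl of step 10 takes to 19.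

2. Step 7 (iridium-catalysed etherification). What may go wrong: slow attack by the chelated, electron-poor aryloxide, loss of branched selectivity or of enantiomeric purity through reversible ionisation of the electron-rich benzylic ether, and competing attack by methoxide. Fallback (stereocentre made on an alcohol, C–O bond formed by SN2 inversion): the fallback sets out from 5. Addition of CH2=CHMgBr (THF, −78 °C) should give the racemic 1-arylallyl alcohol F4. Acylation with Candida antarctica lipase B and vinyl acetate (hexane, rt), which by the usual empirical rule for secondary alcohols acylates the R enantiomer, should give the (R)-acetate F5, separated from unreacted (S)-alcohol. K2CO3 in MeOH should free the (R)-alcohol F6. Mitsunobu etherification with 11 (PPh3, DIAD, toluene, −20 → 0 °C) should proceed with inversion and give 13, where the route is rejoined.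

3. Step 10 (global unmasking). What may go wrong: acid-promoted cyclisation of the freed ring-B phenol onto a neighbouring prenyl group, addition of HCl or MeOH to the prenyl alkenes, and partial epimerisation at C2 through reversible opening of ring C if long heating is needed. Fallback (two stages without protic acid): the fallback sets out from 15. Et3N·3HF (THF, 0 °C) should cleave only the silyl enol ether and give 16 as an isolated compound. Me3SiOTf with 2,2'-bipyridyl (MeCN, 0 °C) should then exchange both aryl MOM ethers for silyl ethers, giving the bis(trimethylsilyl) ether F7, which water added at the end hydrolyses to 19, where the route is rejoined.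

**Further compounds**

F1 | step 9 | (2E)-1-[2-hydroxy-4-(methoxymethoxy)phenyl]-3-[4-(methoxymethoxy)-3,5-bis(3-methylbut-2-en-1-yl)phenyl]prop-2-en-1-one | COCOc1ccc(C(=O)/C=C/c2cc(CC=C(C)C)c(OCOC)c(CC=C(C)C)c2)c(O)c1
F2 | step 9 | racemic 7-(methoxymethoxy)-2-[4-(methoxymethoxy)-3,5-bis(3-methylbut-2-en-1-yl)phenyl]-2,3-dihydro-4H-chromen-4-one | CC(C)=CCc1cc(C2CC(=O)c3ccc(OCOC)cc3O2)cc(CC=C(C)C)c1OCOC
F3 | step 9 | (2R,4R)-7-(methoxymethoxy)-2-[4-(methoxymethoxy)-3,5-bis(3-methylbut-2-en-1-yl)phenyl]-3,4-dihydro-2H-chromen-4-ol | CC(C)=CCc1cc([C@H]2C[C@@H](O)c3ccc(OCOC)cc3O2)cc(CC=C(C)C)c1OCOC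
F4 | step 7 | racemic 1-[4-(methoxymethoxy)-3,5-bis(3-methylbut-2-en-1-yl)phenyl]prop-2-en-1-ol | C=CC(O)c1cc(CC=C(C)C)c(OCOC)c(CC=C(C)C)c1
F5 | step 7 | (1R)-1-[4-(methoxymethoxy)-3,5-bis(3-methylbut-2-en-1-yl)phenyl]prop-2-en-1-yl acetate | CC(=O)O[C@H](C=C)c1cc(CC=C(C)C)c(OCOC)c(CC=C(C)C)c1
F6 | step 7 | (1R)-1-[4-(methoxymethoxy)-3,5-bis(3-methylbut-2-en-1-yl)phenyl]prop-2-en-1-ol | O[C@H](C=C)c1cc(CC=C(C)C)c(OCOC)c(CC=C(C)C)c1
F7 | step 10 | (2S)-2-[3,5-bis(3-methylbut-2-en-1-yl)-4-(trimethylsilyloxy)phenyl]-7-(trimethylsilyloxy)-2,3-dihydro-4H-chromen-4-one | CC(C)=CCc1cc([C@@H]2CC(=O)c3ccc(O[Si](C)(C)C)cc3O2)cc(CC=C(C)C)c1O[Si](C)(C)C
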